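**Retrosynthetic overview**
1. Numbering (daucane): ring A = cyclopentane C1–C5 (C1 quaternary with CH3, C4 carbinol with i-Pr, C5 ring-fusion CH); ring B = cycloheptene C1–C10(O-angeloyl)–C9=C8(CH3)–C7–C6(O-anisoyl)–C5.
2. The angelate is removed from C10 (last step), then ring B is opened at its only double bond, C8=C9, by ring-closing metathesis of a C10 vinyl carbinol with a C6 methallyl arm. The enabling feature is that C8=C9 lies between the allylic C10–O and homoallylic C6–O carbons, which sit trans on the adjacent ring-A atoms C1 and C5, so both olefin arms are carbonyl-addition products and close to an unstrained trans-fused bicyclo[5.3.0] system.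
3. The C10 carbinol comes from CBS reduction of a vinyl ketone, made by a Mannich sequence from a C1 acetyl group that is carried as a Tamao-oxidisable 1-silylethenyl group. The C6 anisoate is installed before the C10 oxygen exists as an alcohol, so the two secondary oxygens never compete. C4 comes from i-Pr addition to the ring-A ketone.
4. One catalytic event (Cu–NHC conjugate addition of a 1-silylethenylalane to 3-methylcyclopent-2-enone) sets C1; the aluminium enolate aldol with 3-methylbut-3-enal relays C5 and C6 in the same flask; C4 and C10 follow by substrate and reagent control.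
5. Ring order: ring A is bought with the starting enone, ring B is closed in step 9; no protecting groups are used.

Key step: step 9

Remark (assumption on the chemistry): the 1-(benzyldimethylsilyl)ethenyl group at C1 is taken to be clearly larger than the C1 methyl group, so that it directs the enolate face in step 3.

Step 1
Reactants: 1 benzylchlorodimethylsilane; 2 ethynylmagnesium bromide
Product: 3 benzyl(ethynyl)dimethylsilane
Conditions: HC≡CMgBr (0.5 M in THF), THF, 0 °C → rt
Reagents that add atoms: none
Why: Nucleophilic substitution at silicon by the alkynyl Grignard reagent (standard ethynylsilane synthesis); no stereocentre is involved.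

Step 2
Reactants: 4 3-methylbut-3-en-1-ol
Product: 5 3-methylbut-3-enal
Conditions: Dess–Martin periodinane, CH2Cl2, 0 °C; filtered, dried over molecular sieves, used at once as a cold solution
Reagents that add atoms: none
Why: Dess–Martin oxidation is mild and fast enough to give the β,γ-unsaturated aldehyde without migration of the double bond into conjugation.

Step 3
Reactants: 3 benzyl(ethynyl)dimethylsilane; 6 3-methylcyclopent-2-en-1-one; 5 3-methylbut-3-enal
Product: 9 (2S,3S)-3-[1-(benzyldimethylsilyl)ethenyl]-2-[(1S)-1-hydroxy-3-methylbut-3-en-1-yl]-3-methylcyclopentan-1-one, via alkenylalane 7 (not isolated), via aluminium enolate 8 (not isolated)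
Conditions: 3, i-Bu2AlH, hexanes, 55 °C; then 6, Cu(OTf)2 (5 mol %), chiral sulfonate-bearing imidazolinium salt (N-heterocyclic carbene precursor, 5 mol %, the enantiomer that gives the (S) centre), THF, −78 → −30 °C; then 5 (excess), −78 °C; Rochelle salt work-up
Reagents that add atoms: none
Why: α-Selective hydroalumination gives the 1-silylethenylalane, whose Cu–NHC-catalysed enantioselective conjugate addition to the β-substituted cyclopentenone sets C1 under catalyst control, and the regiodefined aluminium enolate 8 should add to 5 through a closed Zimmerman–Traxler transition state on the face opposite the bulky silylalkenyl group, placing the C5 side chain trans to that group with the anti aldol configuration at C6 (tandem conjugate addition–aldol reaction).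

Step 4
Reactants: 9 (2S,3S)-3-[1-(benzyldimethylsilyl)ethenyl]-2-[(1S)-1-hydroxy-3-methylbut-3-en-1-yl]-3-methylcyclopentan-1-one
Product: 10 (1R,2S,3S)-3-[1-(benzyldimethylsilyl)ethenyl]-2-[(1S)-1-hydroxy-3-methylbut-3-en-1-yl]-3-methyl-1-(propan-2-yl)cyclopentan-1-ol
Conditions: i-PrMgCl (4 equiv), CeCl3 (dried), THF, −78 → −40 °C; NH4Cl work-up
Reagents that add atoms: isopropylmagnesium chloride, CC(C)[Mg]Cl
Why: The organocerium reagent adds to the hindered, enolisable ketone without enolisation or reduction (organocerium carbonyl addition), and attack on the α face, opposite the adjacent C5 side chain and the pseudoaxial C1 methyl group, should give the C4 alcohol with OH β (4R).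

Step 5
Reactants: 10 (1R,2S,3S)-3-[1-(benzyldimethylsilyl)ethenyl]-2-[(1S)-1-hydroxy-3-methylbut-3-en-1-yl]-3-methyl-1-(propan-2-yl)cyclopentan-1-ol
Product: 12 1-[(1S,2S,3R)-3-hydroxy-2-[(1S)-1-hydroxy-3-methylbut-3-en-1-yl]-1-methyl-3-(propan-2-yl)cyclopentyl]ethan-1-one, via alkenylsilanol 11 (not isolated)
Conditions: Bu4NF, THF, 0 °C; then H2O2 (30% aq.), KHCO3, MeOH, rt
Reagents that add atoms: hydrogen peroxide, OO
Why: Tamao–Fleming oxidation of the benzyldimethylsilyl alkene: fluoride cleaves the benzyl–silicon bond to silanol 11, whose alkenyl group migrates to oxygen with peroxide to give the enol and hence the methyl ketone, under conditions that leave the methallyl double bond and all stereocentres untouched.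

Step 6
Reactants: 12 1-[(1S,2S,3R)-3-hydroxy-2-[(1S)-1-hydroxy-3-methylbut-3-en-1-yl]-1-methyl-3-(propan-2-yl)cyclopentyl]ethan-1-one; 13 4-methoxybenzoyl chloride
Product: 14 (1S)-1-[(1S,2R,5S)-5-acetyl-2-hydroxy-5-methyl-2-(propan-2-yl)cyclopentyl]-3-methylbut-3-en-1-yl 4-methoxybenzoate
Conditions: pyridine, DMAP (cat.), CH2Cl2, 0 → 40 °C
Reagents that add atoms: none
Why: Nucleophile-catalysed acylation takes place only at the secondary C6 hydroxyl, the tertiary C4 hydroxyl being too hindered, and a ring hemiketal with the C10 ketone would be a strained trans-fused five-membered ring, so the alcohol stays free to react.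

Step 7
Reactants: 14 (1S)-1-[(1S,2R,5S)-5-acetyl-2-hydroxy-5-methyl-2-(propan-2-yl)cyclopentyl]-3-methylbut-3-en-1-yl 4-methoxybenzoate
Product: 17 (1S)-1-[(1S,2R,5S)-2-hydroxy-5-methyl-2-(propan-2-yl)-5-(prop-2-enoyl)cyclopentyl]-3-methylbut-3-en-1-yl 4-methoxybenzoate, via Mannich base 15 (not isolated), via ammonium iodide 16 (not isolated)
Conditions: LiN(SiMe3)2 (2.2 equiv), THF, −78 °C; Me2N=CH2 I, −78 → 0 °C; aqueous work-up; then MeI, K2CO3, CH2Cl2, rt
Reagents that add atoms: dimethyl(methylidene)ammonium iodide (Eschenmoser's salt), C=[N+](C)C.[I-]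
Why: The ketone can enolise only towards its methyl group because C1 is quaternary, so the Mannich reaction with Eschenmoser's salt followed by N-methylation and E1cB loss of trimethylamine should give the vinyl ketone (Mannich–elimination sequence).

Step 8
Reactants: 17 (1S)-1-[(1S,2R,5S)-2-hydroxy-5-methyl-2-(propan-2-yl)-5-(prop-2-enoyl)cyclopentyl]-3-methylbut-3-en-1-yl 4-methoxybenzoate
Product: 18 (1S)-1-[(1S,2R,5S)-2-hydroxy-5-[(1R)-1-hydroxyprop-2-en-1-yl]-5-methyl-2-(propan-2-yl)cyclopentyl]-3-methylbut-3-en-1-yl 4-methoxybenzoate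
Conditions: (S)-2-methyl-CBS-oxazaborolidine (0.5 equiv), catecholborane (3 equiv), toluene, −78 °C; MeOH quench
Reagents that add atoms: none
Why: Corey–Bakshi–Shibata reduction: the (S)-oxazaborolidine distinguishes the quaternary C1 (large) from the vinyl group (small) and delivers hydride 1,2 to give the (R)-carbinol at C10, the same sense expected from the Felkin–Anh preference of the substrate (matched case).

Step 9
Reactants: 18 (1S)-1-[(1S,2R,5S)-2-hydroxy-5-[(1R)-1-hydroxyprop-2-en-1-yl]-5-methyl-2-(propan-2-yl)cyclopentyl]-3-methylbut-3-en-1-yl 4-methoxybenzoate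
Product: 19 (1S,4R,5S,6S,10R)-4,10-dihydroxydauc-8-en-6-yl 4-methoxybenzoate
Conditions: second-generation Hoveyda–Grubbs catalyst (10 mol %), 1,4-benzoquinone (20 mol %), toluene (3 mM), 80 °C
Reagents that add atoms: none
Why: The ruthenium alkylidene loads on the monosubstituted vinyl group at C9, adds across the 1,1-disubstituted methallyl double bond at C8 to a ruthenacyclobutane, and retro-[2+2] with loss of ethene forms the C8=C9 bond (ring-closing olefin metathesis, the standard route to trisubstituted cycloheptenes). Ring B is closed in the seven-membered mode between two olefin arms held on the trans-1,2 positions C1 and C5 of ring A, which gives the unstrained trans-fused bicyclo[5.3.0]decene. No stereocentre is formed; the five set earlier (C1, C4, C5, C6, C10) are not touched, and the metathesis itself fixes the position and the only possible (ring-cis) geometry of the alkene. The step needs cyclisation to win over intermolecular cross-metathesis and over ruthenium hydride isomerisation of the allylic alcohol; high dilution, the free allylic hydroxyl that speeds loading at C9, the absence of any other reactive alkene and added benzoquinone should secure this.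

Step 10
Reactants: 19 (1S,4R,5S,6S,10R)-4,10-dihydroxydauc-8-en-6-yl 4-methoxybenzoate; 20 angelic acid
Product: 22 target (1S,4R,5S,6S,10R)-4-hydroxy-10-[(Z)-2-methylbut-2-enoyloxy]dauc-8-en-6-yl 4-methoxybenzoate, via mixed anhydride 21 (not isolated)
Conditions: 20, 2,4,6-trichlorobenzoyl chloride, Et3N, toluene, rt; then 19, toluene, 80 °C (no DMAP)
Reagents that add atoms: none
Why: Yamaguchi-type esterification through mixed anhydride 21 without a nucleophilic catalyst acylates the secondary allylic C10 hydroxyl with retention at C10 and should avoid Z to E isomerisation of the angelate, while the tertiary C4 hydroxyl does not react.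

**Compound list**
1 | benzylchlorodimethylsilane | C[Si](C)(Cl)Cc1ccccc1 | starting material
2 | ethynylmagnesium bromide | C#C[Mg]Br | starting material
3 | benzyl(ethynyl)dimethylsilane | C#C[Si](C)(C)Cc1ccccc1 | intermediate
4 | 3-methylbut-3-en-1-ol | CC(=C)CCO | starting material
5 | 3-methylbut-3-enal | CC(=C)CC=O | intermediate
6 | 3-methylcyclopent-2-en-1-one | CC1=CC(=O)CC1 | starting material
7 | [1-(benzyldimethylsilyl)ethenyl]bis(2-methylpropyl)alumane | C=C([Al](CC(C)C)CC(C)C)[Si](C)(C)Cc1ccccc1 | intermediate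
8 | bis(2-methylpropyl)aluminium enolate (towards C5) of (S)-3-[1-(benzyldimethylsilyl)ethenyl]-3-methylcyclopentanone | C=C([Si](C)(C)Cc2ccccc2)[C@@]1(C)CCC(O[Al](CC(C)C)CC(C)C)=C1 | intermediate
9 | (2S,3S)-3-[1-(benzyldimethylsilyl)ethenyl]-2-[(1S)-1-hydroxy-3-methylbut-3-en-1-yl]-3-methylcyclopentan-1-one | C=C([Si](C)(C)Cc2ccccc2)[C@@]1(C)CCC(=O)[C@@H]1[C@@H](O)CC(C)=C | intermediate
10 | (1R,2S,3S)-3-[1-(benzyldimethylsilyl)ethenyl]-2-[(1S)-1-hydroxy-3-methylbut-3-en-1-yl]-3-methyl-1-(propan-2-yl)cyclopentan-1-ol | C=C([Si](C)(C)Cc2ccccc2)[C@@]1(C)CC[C@@](O)(C(C)C)[C@@H]1[C@@H](O)CC(C)=C | intermediate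
11 | alkenyl(dimethyl)silanol corresponding to 10 (benzyl on silicon replaced by OH) | C=C([Si](C)(C)O)[C@@]1(C)CC[C@@](O)(C(C)C)[C@@H]1[C@@H](O)CC(C)=C | intermediate
12 | 1-[(1S,2S,3R)-3-hydroxy-2-[(1S)-1-hydroxy-3-methylbut-3-en-1-yl]-1-methyl-3-(propan-2-yl)cyclopentyl]ethan-1-one | CC(=O)[C@@]1(C)CC[C@@](O)(C(C)C)[C@@H]1[C@@H](O)CC(C)=C | intermediate
13 | 4-methoxybenzoyl chloride | COc1ccc(cc1)C(Cl)=O | starting material
14 | (1S)-1-[(1S,2R,5S)-5-acetyl-2-hydroxy-5-methyl-2-(propan-2-yl)cyclopentyl]-3-methylbut-3-en-1-yl 4-methoxybenzoate | CC(=O)[C@@]1(C)CC[C@@](O)(C(C)C)[C@@H]1[C@@H](OC(=O)c2ccc(OC)cc2)CC(C)=C | intermediate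
15 | Mannich base: 3-(dimethylamino)propanoyl analogue of 14 | CN(C)CCC(=O)[C@@]1(C)CC[C@@](O)(C(C)C)[C@@H]1[C@@H](OC(=O)c2ccc(OC)cc2)CC(C)=C | intermediate
16 | trimethylammonium iodide derived from 15 | C[N+](C)(C)CCC(=O)[C@@]1(C)CC[C@@](O)(C(C)C)[C@@H]1[C@@H](OC(=O)c2ccc(OC)cc2)CC(C)=C.[I-] | intermediate
17 | (1S)-1-[(1S,2R,5S)-2-hydroxy-5-methyl-2-(propan-2-yl)-5-(prop-2-enoyl)cyclopentyl]-3-methylbut-3-en-1-yl 4-methoxybenzoate | C=CC(=O)[C@@]1(C)CC[C@@](O)(C(C)C)[C@@H]1[C@@H](OC(=O)c2ccc(OC)cc2)CC(C)=C | intermediate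
18 | (1S)-1-[(1S,2R,5S)-2-hydroxy-5-[(1R)-1-hydroxyprop-2-en-1-yl]-5-methyl-2-(propan-2-yl)cyclopentyl]-3-methylbut-3-en-1-yl 4-methoxybenzoate | C=C[C@@H](O)[C@@]1(C)CC[C@@](O)(C(C)C)[C@@H]1[C@@H](OC(=O)c2ccc(OC)cc2)CC(C)=C | intermediate
19 | (1S,4R,5S,6S,10R)-4,10-dihydroxydauc-8-en-6-yl 4-methoxybenzoate (trans-fused; 4β-OH, 6α-OAr, 10α-OH) | O[C@@H]1C=C(C)C[C@H](OC(=O)c2ccc(OC)cc2)[C@@H]2[C@]1(C)CC[C@@]2(O)C(C)C | intermediate
20 | angelic acid, (Z)-2-methylbut-2-enoic acid | C/C=C(/C)C(=O)O | starting material
21 | (Z)-2-methylbut-2-enoic 2,4,6-trichlorobenzoic anhydride | C/C=C(/C)C(=O)OC(=O)c1c(Cl)cc(Cl)cc1Cl | intermediate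
22 | (1S,4R,5S,6S,10R)-4-hydroxy-10-[(Z)-2-methylbut-2-enoyloxy]dauc-8-en-6-yl 4-methoxybenzoate | C/C=C(/C)C(=O)O[C@@H]1C=C(C)C[C@H](OC(=O)c2ccc(OC)cc2)[C@@H]2[C@]1(C)CC[C@@]2(O)C(C)C | target

Total step count: 10. Longest linear sequence: 9 steps (steps 1 and 3 to 10; step 2 is a one-step side branch).

**Steps most likely to fail**

Step 3 (one-flask conjugate addition–aldol). The aluminium enolate may be captured incompletely or with poor face selectivity, through competing 1,2-addition of surplus alkenylalane to the aldehyde, proton transfer, or erosion of the trans/anti selectivity. The fallback sets out from 8: the enolate is silylated in the flask with Me3SiCl to benzyl(dimethyl){1-[(1S)-1-methyl-3-(trimethylsilyloxy)cyclopent-2-en-1-yl]ethenyl}silane F1, which is isolated free of aluminium and copper. MeLi in THF at 0 °C then regenerates the regiodefined lithium enolate F2, and its aldol addition to 5 at −78 °C through a closed transition state comes back to the route at 9.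

Step 9 (ring-closing metathesis). Closure at the two hindered olefins may be slow, so that oligomerisation by cross-metathesis or isomerisation of the allylic alcohol by ruthenium hydrides takes over. The fallback sets out from 14 and forms the same C8–C9 bond by carbonyl condensation. Ozonolysis of the methallyl group (O3, CH2Cl2, −78 °C; Me2S) gives the diketone (1S)-1-[(1S,2R,5S)-5-acetyl-2-hydroxy-5-methyl-2-(propan-2-yl)cyclopentyl]-3-oxobutyl 4-methoxybenzoate F3. The C10 ketone can enolise only towards C9, and the competing five-membered closure would give a trans-fused bicyclo[3.3.0]octane, so acid-catalysed intramolecular aldol condensation (TsOH, benzene, 60 °C; acid to avoid E1cB loss of the anisate) should close ring B to the cycloheptenone (1S,4R,5S,6S)-4-hydroxy-10-oxodauc-8-en-6-yl 4-methoxybenzoate F4. Reagent-controlled Corey–Bakshi–Shibata reduction of its C10 ketone [(S)-oxazaborolidine, catecholborane, −78 °C] comes back to the route at 19; here the reagent must override the ring's expected preference for hydride attack anti to the C1 methyl group.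

Step 10 (angelate formation). Acylation of the neopentyl-type allylic alcohol may be sluggish, and the acyl group may isomerise from Z to E (tiglate). The fallback sets out from 19: esterification with 2-[bis(2,2,2-trifluoroethoxy)phosphoryl]propanoic acid (DCC, DMAP, CH2Cl2) gives the phosphonopropionate (1S,4R,5S,6S,10R)-10-{2-[bis(2,2,2-trifluoroethoxy)phosphoryl]propanoyloxy}-4-hydroxydauc-8-en-6-yl 4-methoxybenzoate F5. Still–Gennari olefination with acetaldehyde [KN(SiMe3)2, 18-crown-6, THF, −78 °C] then builds the (Z)-2-methylbut-2-enoate on the molecule and comes back to the route at 22.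

Further compounds
F1 | step 3 | benzyl(dimethyl){1-[(1S)-1-methyl-3-(trimethylsilyloxy)cyclopent-2-en-1-yl]ethenyl}silane | C=C([Si](C)(C)Cc2ccccc2)[C@@]1(C)CCC(O[Si](C)(C)C)=C1
F2 | step 3 | lithium (3S)-3-[1-(benzyldimethylsilyl)ethenyl]-3-methylcyclopent-1-en-1-olate | C=C([Si](C)(C)Cc2ccccc2)[C@@]1(C)CCC(O[Li])=C1
F3 | step 9 | (1S)-1-[(1S,2R,5S)-5-acetyl-2-hydroxy-5-methyl-2-(propan-2-yl)cyclopentyl]-3-oxobutyl 4-methoxybenzoate | CC(=O)[C@@]1(C)CC[C@@](O)(C(C)C)[C@@H]1[C@@H](OC(=O)c2ccc(OC)cc2)CC(C)=O
F4 | step 9 | (1S,4R,5S,6S)-4-hydroxy-10-oxodauc-8-en-6-yl 4-methoxybenzoate | O=C1C=C(C)C[C@H](OC(=O)c2ccc(OC)cc2)[C@@H]2[C@]1(C)CC[C@@]2(O)C(C)C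
F5 | step 10 | (1S,4R,5S,6S,10R)-10-{2-[bis(2,2,2-trifluoroethoxy)phosphoryl]propanoyloxy}-4-hydroxydauc-8-en-6-yl 4-methoxybenzoate (both epimers at the phosphonate carbon) | CC(C(=O)O[C@@H]1C=C(C)C[C@H](OC(=O)c2ccc(OC)cc2)[C@@H]2[C@]1(C)CC[C@@]2(O)C(C)C)P(=O)(OCC(F)(F)F)OCC(F)(F)F
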